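**Retrosynthetic overview**
- The target is a flavonol in which ring A carries O1 on C8a and the C4 carbonyl carbon on the neighbouring C4a. This ortho oxygen/acyl pair is what a single aryne can take up from one carboxylic acid.
- Target ⇐ (hydrogenolysis, S–O cleavage of a C5 triflate, C3 hydroxylation through the 2,3-epoxide) 5-triflyloxyflavone ⇐ (6-endo-dig closure O1–C2) ortho-hydroxyaryl ynone.
- Key disconnection: O1–C8a and C4–C4a of the ynone, formed together by insertion of 5,6-dimethoxy-3-(triflyloxy)benzyne into the C–O bond of a ring B arylpropiolic acid. The triflate left at C5 steers the addition and masks the 5-OH.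
- The aryne precursor comes from 2-hydroxy-4,5-dimethoxybenzaldehyde (bromination, Dakin oxidation, retro-Brook silyl shift, bis-triflation). The propiolic acid comes from methyl 3,5-dihydroxy-4-methoxybenzoate (benzylation, reduction/oxidation, alkyne homologation, carboxylation).
- Ring order: rings A and B are bought as benzenoid starting materials; ring C (the γ-pyrone) is the only ring formed, in step 11, after the key step.

Key step: step 10

Remark: the target has no stereocentre; the only stereocentres on the route are those of the racemic 2,3-epoxide formed and consumed in step 12. Both starting materials are taken as purchased.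

**Route**

Step 1
Reactants: 1 2-hydroxy-4,5-dimethoxybenzaldehyde
Product: 2 3-bromo-2-hydroxy-4,5-dimethoxybenzaldehyde
Conditions: NBS, MeCN, 0 °C to rt
Reagents that add atoms: N-bromosuccinimide, O=C1CCC(=O)N1Br
Why: Electrophilic aromatic bromination should go to C3, the only free position ortho to the phenol and to the C4 methoxy group, whereas C6 is deactivated by the ortho formyl group.

Step 2
Reactants: 2 3-bromo-2-hydroxy-4,5-dimethoxybenzaldehyde
Product: 4 3-bromo-4,5-dimethoxybenzene-1,2-diol, via aryl formate 3 (not isolated)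
Conditions: H2O2 (30% aq.), NaOH, THF/H2O, 0 °C, N2; then Na2S2O3, HCl
Reagents that add atoms: hydrogen peroxide, OO
Why: Dakin oxidation, in which hydroperoxide adds to the aldehyde of the electron-rich ortho-hydroxybenzaldehyde, the aryl group migrates to oxygen to give formate 3 and hydroxide hydrolyses it to the catechol.

Step 3
Reactants: 4 3-bromo-4,5-dimethoxybenzene-1,2-diol
Product: 8 4,5-dimethoxy-3-(trimethylsilyl)benzene-1,2-diol, via bis(trimethylsilyl) ether 5 (not isolated), via aryllithium 6 (not isolated), via lithium silylphenoxide 7 (not isolated)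
Conditions: HMDS, THF, 65 °C, then evaporation; n-BuLi, THF, −78 °C to rt; MeOH, sat. aq. NH4Cl
Reagents that add atoms: hexamethyldisilazane, C[Si](C)(C)N[Si](C)(C)C
Why: O-silylation, bromine–lithium exchange and a 1,3 O-to-C silyl shift (retro-Brook rearrangement) from the neighbouring silyl ether should place the trimethylsilyl group on C3 without any acid, and the remaining aryl silyl ether is solvolysed on work-up.

Step 4
Reactants: 8 4,5-dimethoxy-3-(trimethylsilyl)benzene-1,2-diol
Product: 9 4,5-dimethoxy-3-(trimethylsilyl)-1,2-phenylene bis(trifluoromethanesulfonate)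
Conditions: Tf2O, pyridine, CH2Cl2, 0 °C to rt
Reagents that add atoms: trifluoromethanesulfonic anhydride, O=S(=O)(OS(=O)(=O)C(F)(F)F)C(F)(F)F
Why: O-sulfonylation of both phenols with triflic anhydride, the standard way to turn an ortho-silylphenol into an ortho-silylaryl triflate, also removes the air-sensitive catechol.

Step 5
Reactants: 10 methyl 3,5-dihydroxy-4-methoxybenzoate
Product: 11 methyl 3,5-bis(benzyloxy)-4-methoxybenzoate
Conditions: BnBr, K2CO3, DMF, 60 °C
Reagents that add atoms: benzyl bromide, BrCc1ccccc1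
Why: Williamson ether synthesis on both phenols gives benzyl ethers that withstand hydride, organolithium, fluoride and dioxirane and are removed at the end by hydrogenolysis.

Step 6
Reactants: 11 methyl 3,5-bis(benzyloxy)-4-methoxybenzoate
Product: 12 [3,5-bis(benzyloxy)-4-methoxyphenyl]methanol
Conditions: LiAlH4, THF, 0 °C
Reagents that add atoms: none
Why: Hydride reduction of the ester to the benzylic alcohol with LiAlH4 leaves benzyl and methyl ethers untouched.

Step 7
Reactants: 12 [3,5-bis(benzyloxy)-4-methoxyphenyl]methanol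
Product: 13 3,5-bis(benzyloxy)-4-methoxybenzaldehyde
Conditions: MnO2, CH2Cl2, rt
Reagents that add atoms: none
Why: Oxidation of a benzylic alcohol with activated MnO2 stops at the aldehyde.

Step 8
Reactants: 13 3,5-bis(benzyloxy)-4-methoxybenzaldehyde
Product: 14 1,3-bis(benzyloxy)-5-ethynyl-2-methoxybenzene
Conditions: dimethyl (1-diazo-2-oxopropyl)phosphonate, K2CO3, MeOH/THF, rt
Reagents that add atoms: dimethyl (1-diazo-2-oxopropyl)phosphonate, CC(=O)C(=[N+]=[N-])P(=O)(OC)OC
Why: Seyferth–Gilbert homologation in the Ohira–Bestmann variant, in which the diazophosphonate anion released by methanolysis olefinates the aldehyde and the alkylidene carbene rearranges by 1,2-hydrogen shift to the terminal alkyne.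

Step 9
Reactants: 14 1,3-bis(benzyloxy)-5-ethynyl-2-methoxybenzene
Product: 16 3-[3,5-bis(benzyloxy)-4-methoxyphenyl]propiolic acid, via lithium acetylide 15 (not isolated)
Conditions: n-BuLi, THF, −78 °C; CO2; then 1 M HCl
Reagents that add atoms: carbon dioxide, O=C=O
Why: Deprotonation of the terminal alkyne and carboxylation of the lithium acetylide with CO2 should give the arylpropiolic acid after acidification.

Step 10
Reactants: 9 4,5-dimethoxy-3-(trimethylsilyl)-1,2-phenylene bis(trifluoromethanesulfonate); 16 3-[3,5-bis(benzyloxy)-4-methoxyphenyl]propiolic acid (1.5 equiv)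
Product: 19 1-[2-hydroxy-3,4-dimethoxy-6-(trifluoromethanesulfonyloxy)phenyl]-3-[3,5-bis(benzyloxy)-4-methoxyphenyl]prop-2-yn-1-one, via sodium carboxylate 17 (not isolated), via aryne 18 (not isolated)
Conditions: NaH (1.0 equiv to 16), THF, 0 °C; then CsF, 18-crown-6, slow addition of 9, THF, rt to 40 °C; then 1 M HCl, 0 °C
Reagents that add atoms: none
Why: Fluoride attacks silicon in 9 and the carbanion expels the triflate on the neighbouring carbon, the only one ortho to silicon, to give 5,6-dimethoxy-3-(triflyloxy)benzyne 18. Carboxylate 17 adds through oxygen to the aryne carbon that becomes C8a, and the aryl anion at C4a attacks the ester carbonyl through a four-membered alkoxide that opens to the ketone phenoxide (an anionic Fries-type 1,3 O-to-C acyl shift), so O1–C8a and C4–C4a form in one operation. The closest known reaction type is the insertion of arynes into the C–O bond of carboxylic acids to give ortho-hydroxyaryl ketones, arylpropiolic acids included, together with the regiocontrolled capture of carbonyl compounds by 3-triflyloxyarynes. No ring is closed and no stereocentre is formed: because the acid is deprotonated beforehand with loss of H2, no proton donor is present to turn the aryl anion into the aryl ester or to let the phenoxide complete a conjugate addition to the ynone before the cold acidic quench. The selectivity needed is attack at the aryne carbon remote from the triflate, and it should be secured because the triflyloxy group is more inductively withdrawing and larger than the methoxy group on the other flank, so the aryne is distorted towards attack next to OMe and the charge develops next to OTf. The C5 triflate is not ortho to silicon, cannot be eliminated by fluoride and stays as the masked 5-OH, while slow addition of 9 to excess carboxylate limits arylation of the product phenoxide.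

Step 11
Reactants: 19 1-[2-hydroxy-3,4-dimethoxy-6-(trifluoromethanesulfonyloxy)phenyl]-3-[3,5-bis(benzyloxy)-4-methoxyphenyl]prop-2-yn-1-one
Product: 20 2-[3,5-bis(benzyloxy)-4-methoxyphenyl]-7,8-dimethoxy-4-oxo-4H-chromen-5-yl trifluoromethanesulfonate
Conditions: DMAP (20 mol %), DMF, rt
Reagents that add atoms: none
Why: Nucleophilic-base catalysed cyclisation of an ortho-alkynoylphenol, in which DMAP adds to the ynone β-carbon and the phenol oxygen replaces it by addition–elimination, should give only the 6-endo product (O1–C2 bond, ring C) and no aurone.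

Step 12
Reactants: 20 2-[3,5-bis(benzyloxy)-4-methoxyphenyl]-7,8-dimethoxy-4-oxo-4H-chromen-5-yl trifluoromethanesulfonate
Product: 22 2-[3,5-bis(benzyloxy)-4-methoxyphenyl]-3-hydroxy-7,8-dimethoxy-4-oxo-4H-chromen-5-yl trifluoromethanesulfonate, via flavone epoxide 21 (not isolated)
Conditions: DMDO (acetone solution), CH2Cl2, 0 °C to rt; evaporation; then p-TsOH·H2O (cat.), CH2Cl2, rt
Reagents that add atoms: dimethyldioxirane, CC1(C)OO1
Why: Dioxirane epoxidation of the enol-ether-like C2=C3 bond of the flavone followed by acid-catalysed opening at C2 to the oxocarbenium ion and loss of the C3 proton should give the 3-hydroxyflavone, so the two stereocentres of racemic 21 disappear, and the triflate keeps ring A electron-poor towards the oxidant.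

Step 13
Reactants: 22 2-[3,5-bis(benzyloxy)-4-methoxyphenyl]-3-hydroxy-7,8-dimethoxy-4-oxo-4H-chromen-5-yl trifluoromethanesulfonate
Product: 23 2-[3,5-bis(benzyloxy)-4-methoxyphenyl]-3,5-dihydroxy-7,8-dimethoxy-4H-chromen-4-one
Conditions: Et4NOH (aq.), 1,4-dioxane, rt, Ar; then 1 M HCl
Reagents that add atoms: none
Why: Hydroxide attacks the sulfur of the aryl triflate (S–O cleavage, a known mild de-triflation) and releases the C5 phenoxide, while the flavonol is held as its less electrophilic 3-olate and oxygen is excluded.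

Step 14
Reactants: 23 2-[3,5-bis(benzyloxy)-4-methoxyphenyl]-3,5-dihydroxy-7,8-dimethoxy-4H-chromen-4-one
Product: 24 2-(3,5-dihydroxy-4-methoxyphenyl)-3,5-dihydroxy-7,8-dimethoxy-4H-chromen-4-one
Conditions: H2 (1 atm), Pd/C (10 wt%), THF/MeOH, rt
Reagents that add atoms: none
Why: Hydrogenolysis of both benzyl ethers over Pd/C should leave the C2=C3 bond of the γ-pyrone untouched, and it is placed after step 13 because an aryl triflate could be reduced to C–H under these conditions.

**Compound list**

1 | 2-hydroxy-4,5-dimethoxybenzaldehyde | COc1cc(O)c(C=O)cc1OC | starting material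
2 | 3-bromo-2-hydroxy-4,5-dimethoxybenzaldehyde | COc1cc(C=O)c(O)c(Br)c1OC | intermediate
3 | 3-bromo-2-hydroxy-4,5-dimethoxyphenyl formate | COc1cc(OC=O)c(O)c(Br)c1OC | intermediate (not isolated)
4 | 3-bromo-4,5-dimethoxybenzene-1,2-diol | COc1cc(O)c(O)c(Br)c1OC | intermediate
5 | 3-bromo-4,5-dimethoxy-1,2-bis(trimethylsilyloxy)benzene | COc1cc(O[Si](C)(C)C)c(O[Si](C)(C)C)c(Br)c1OC | intermediate (not isolated)
6 | [2,3-dimethoxy-5,6-bis(trimethylsilyloxy)phenyl]lithium | COc1cc(O[Si](C)(C)C)c(O[Si](C)(C)C)c([Li])c1OC | intermediate (not isolated)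
7 | lithium 3,4-dimethoxy-2-(trimethylsilyl)-6-(trimethylsilyloxy)phenolate | COc1cc(O[Si](C)(C)C)c([O-])c([Si](C)(C)C)c1OC.[Li+] | intermediate (not isolated)
8 | 4,5-dimethoxy-3-(trimethylsilyl)benzene-1,2-diol | COc1cc(O)c(O)c([Si](C)(C)C)c1OC | intermediate
9 | 4,5-dimethoxy-3-(trimethylsilyl)-1,2-phenylene bis(trifluoromethanesulfonate) | COc1cc(OS(=O)(=O)C(F)(F)F)c(OS(=O)(=O)C(F)(F)F)c([Si](C)(C)C)c1OC | intermediate (key-step precursor)
10 | methyl 3,5-dihydroxy-4-methoxybenzoate | COC(=O)c1cc(O)c(OC)c(O)c1 | starting material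
11 | methyl 3,5-bis(benzyloxy)-4-methoxybenzoate | COC(=O)c1cc(OCc2ccccc2)c(OC)c(OCc2ccccc2)c1 | intermediate
12 | [3,5-bis(benzyloxy)-4-methoxyphenyl]methanol | OCc1cc(OCc2ccccc2)c(OC)c(OCc2ccccc2)c1 | intermediate
13 | 3,5-bis(benzyloxy)-4-methoxybenzaldehyde | O=Cc1cc(OCc2ccccc2)c(OC)c(OCc2ccccc2)c1 | intermediate
14 | 1,3-bis(benzyloxy)-5-ethynyl-2-methoxybenzene | C#Cc1cc(OCc2ccccc2)c(OC)c(OCc2ccccc2)c1 | intermediate
15 | {[3,5-bis(benzyloxy)-4-methoxyphenyl]ethynyl}lithium | [Li]C#Cc1cc(OCc2ccccc2)c(OC)c(OCc2ccccc2)c1 | intermediate (not isolated)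
16 | 3-[3,5-bis(benzyloxy)-4-methoxyphenyl]propiolic acid | OC(=O)C#Cc1cc(OCc2ccccc2)c(OC)c(OCc2ccccc2)c1 | intermediate (key-step precursor)
17 | sodium 3-[3,5-bis(benzyloxy)-4-methoxyphenyl]propiolate | [Na+].[O-]C(=O)C#Cc1cc(OCc2ccccc2)c(OC)c(OCc2ccccc2)c1 | intermediate (not isolated)
18 | 5,6-dimethoxy-3-(trifluoromethanesulfonyloxy)benzyne | COC1=C(OC)C=C(OS(=O)(=O)C(F)(F)F)C#C1 | intermediate (not isolated)
19 | 1-[2-hydroxy-3,4-dimethoxy-6-(trifluoromethanesulfonyloxy)phenyl]-3-[3,5-bis(benzyloxy)-4-methoxyphenyl]prop-2-yn-1-one | COc1cc(OS(=O)(=O)C(F)(F)F)c(C(=O)C#Cc2cc(OCc3ccccc3)c(OC)c(OCc3ccccc3)c2)c(O)c1OC | intermediate (key-step product)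
20 | 2-[3,5-bis(benzyloxy)-4-methoxyphenyl]-7,8-dimethoxy-4-oxo-4H-chromen-5-yl trifluoromethanesulfonate | COc1cc(OS(=O)(=O)C(F)(F)F)c2c(=O)cc(-c3cc(OCc4ccccc4)c(OC)c(OCc4ccccc4)c3)oc2c1OC | intermediate
21 | racemic cis-fused 2,3-epoxide of 20, 1a-[3,5-bis(benzyloxy)-4-methoxyphenyl]-3,4-dimethoxy-7-oxo-1a,7a-dihydro-7H-oxireno[2,3-b]chromen-6-yl trifluoromethanesulfonate (one enantiomer drawn) | COc1cc(OS(=O)(=O)C(F)(F)F)c2C(=O)[C@H]3O[C@@]3(c5cc(OCc4ccccc4)c(OC)c(OCc4ccccc4)c5)Oc2c1OC | intermediate (not isolated)
22 | 2-[3,5-bis(benzyloxy)-4-methoxyphenyl]-3-hydroxy-7,8-dimethoxy-4-oxo-4H-chromen-5-yl trifluoromethanesulfonate | COc1cc(OS(=O)(=O)C(F)(F)F)c2c(=O)c(O)c(-c3cc(OCc4ccccc4)c(OC)c(OCc4ccccc4)c3)oc2c1OC | intermediate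
23 | 2-[3,5-bis(benzyloxy)-4-methoxyphenyl]-3,5-dihydroxy-7,8-dimethoxy-4H-chromen-4-one | COc1cc(O)c2c(=O)c(O)c(-c3cc(OCc4ccccc4)c(OC)c(OCc4ccccc4)c3)oc2c1OC | intermediate
24 | 2-(3,5-dihydroxy-4-methoxyphenyl)-3,5-dihydroxy-7,8-dimethoxy-4H-chromen-4-one | COc1cc(O)c2c(=O)c(O)c(-c3cc(O)c(OC)c(O)c3)oc2c1OC | target

**Step count**

Total: 14 steps (ring A branch steps 1–4, ring B branch steps 5–9, common steps 10–14).
Longest linear sequence: 10 steps (steps 5–9, then 10–14, from compound 10).

**Steps most likely to fail**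

Step 10. The carboxylate may add with poor regiocontrol, because a methoxy group on the other flank of the aryne competes with the triflate. The aryl anion next to the C5 triflate may expel that triflate before it captures the acyl group. The product phenoxide may be arylated by further aryne, or may close ring C early with leakage into 5-exo products. The fallback sets out from 9 and 14 and comes back at 19. Aryne 18 is generated from 9 with CsF in DMF at rt and adds across the carbonyl group of the solvent, oxygen at C8a and carbon at C4a, a known aryne–formamide insertion. Aqueous work-up should then release 2-formyl-3-hydroxy-4,5-dimethoxyphenyl trifluoromethanesulfonate F1. Lithium acetylide 15, made from 14 with n-BuLi and used in excess because the first equivalent is spent on the phenol, is added to F1 in THF at −78 °C. This should give racemic 2-{3-[3,5-bis(benzyloxy)-4-methoxyphenyl]-1-hydroxyprop-2-yn-1-yl}-3-hydroxy-4,5-dimethoxyphenyl trifluoromethanesulfonate F2. MnO2 in CH2Cl2 then oxidises the propargylic alcohol to ynone 19. This route needs no carboxylate, no acyl shift and leaves no free phenoxide in the presence of aryne.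

Step 3. Butyllithium may attack silicon of the aryl silyl ethers instead of bromine, the O-to-C silyl migration may stay incomplete so that the aryllithium is protonated, and the free catechol may be oxidised by air during handling. The fallback sets out from 4 and comes back at 8. Benzylation (BnBr, K2CO3, DMF, degassed) should give 1,2-bis(benzyloxy)-3-bromo-4,5-dimethoxybenzene F3. Bromine–lithium exchange with n-BuLi in THF at −78 °C gives [2,3-bis(benzyloxy)-5,6-dimethoxyphenyl]lithium F4, which is silylated directly at carbon with TMSCl to [2,3-bis(benzyloxy)-5,6-dimethoxyphenyl]trimethylsilane F5. Neutral hydrogenolysis (H2, Pd/C, EtOAc) then frees catechol 8 without acid, so the aryl–silicon bond is not at risk.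

Step 13. Under hydroxide the flavonolate may be degraded oxidatively or ring C may be opened by attack at C2 faster than the triflate is cleaved, and any triflate that survives would be reduced to C–H in step 14. The fallback sets out from 20 and comes back at 24. The triflate is cleaved before the 3-hydroxyl exists: Et4NOH in dioxane on 20 should give 2-[3,5-bis(benzyloxy)-4-methoxyphenyl]-5-hydroxy-7,8-dimethoxy-4H-chromen-4-one F6. Benzylation (BnBr, K2CO3, DMF, 60 °C) gives 5-(benzyloxy)-2-[3,5-bis(benzyloxy)-4-methoxyphenyl]-7,8-dimethoxy-4H-chromen-4-one F7. DMDO then gives the racemic 2,3-epoxide 6-(benzyloxy)-1a-[3,5-bis(benzyloxy)-4-methoxyphenyl]-3,4-dimethoxy-1a,7a-dihydro-7H-oxireno[2,3-b]chromen-7-one F8, which catalytic p-TsOH opens to 5-(benzyloxy)-2-[3,5-bis(benzyloxy)-4-methoxyphenyl]-3-hydroxy-7,8-dimethoxy-4H-chromen-4-one F9. Hydrogenolysis (H2, Pd/C) of all three benzyl ethers gives 24.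

**Further compounds**

F1 | step 10 | 2-formyl-3-hydroxy-4,5-dimethoxyphenyl trifluoromethanesulfonate | COc1cc(OS(=O)(=O)C(F)(F)F)c(C=O)c(O)c1OC
F2 | step 10 | 2-{3-[3,5-bis(benzyloxy)-4-methoxyphenyl]-1-hydroxyprop-2-yn-1-yl}-3-hydroxy-4,5-dimethoxyphenyl trifluoromethanesulfonate (racemic) | COc1cc(OS(=O)(=O)C(F)(F)F)c(C(O)C#Cc2cc(OCc3ccccc3)c(OC)c(OCc3ccccc3)c2)c(O)c1OC
F3 | step 3 | 1,2-bis(benzyloxy)-3-bromo-4,5-dimethoxybenzene | COc1cc(OCc2ccccc2)c(OCc2ccccc2)c(Br)c1OC
F4 | step 3 | [2,3-bis(benzyloxy)-5,6-dimethoxyphenyl]lithium | COc1cc(OCc2ccccc2)c(OCc2ccccc2)c([Li])c1OC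
F5 | step 3 | [2,3-bis(benzyloxy)-5,6-dimethoxyphenyl]trimethylsilane | COc1cc(OCc2ccccc2)c(OCc2ccccc2)c([Si](C)(C)C)c1OC
F6 | step 13 | 2-[3,5-bis(benzyloxy)-4-methoxyphenyl]-5-hydroxy-7,8-dimethoxy-4H-chromen-4-one | COc1cc(O)c2c(=O)cc(-c3cc(OCc4ccccc4)c(OC)c(OCc4ccccc4)c3)oc2c1OC
F7 | step 13 | 5-(benzyloxy)-2-[3,5-bis(benzyloxy)-4-methoxyphenyl]-7,8-dimethoxy-4H-chromen-4-one | COc1cc(OCc5ccccc5)c2c(=O)cc(-c3cc(OCc4ccccc4)c(OC)c(OCc4ccccc4)c3)oc2c1OC
F8 | step 13 | 6-(benzyloxy)-1a-[3,5-bis(benzyloxy)-4-methoxyphenyl]-3,4-dimethoxy-1a,7a-dihydro-7H-oxireno[2,3-b]chromen-7-one (racemic cis-fused 2,3-epoxide of F7, one enantiomer drawn) | COc1cc(OCc6ccccc6)c2C(=O)[C@H]3O[C@@]3(c5cc(OCc4ccccc4)c(OC)c(OCc4ccccc4)c5)Oc2c1OC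
F9 | step 13 | 5-(benzyloxy)-2-[3,5-bis(benzyloxy)-4-methoxyphenyl]-3-hydroxy-7,8-dimethoxy-4H-chromen-4-one | COc1cc(OCc5ccccc5)c2c(=O)c(O)c(-c3cc(OCc4ccccc4)c(OC)c(OCc4ccccc4)c3)oc2c1OC
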